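**Remark.** The target is taken as the tautomer drawn (C6 ketone, free 4-hydroxyphenyl group). It has no stereocentre, so the C3 stereocentre of the lactone intermediates is carried racemic and removed in the last step. Benzofuran numbering (O1, C2, C3, C3a, C4–C7, C7a) is used for all intermediates.

## Retrosynthetic overview

1. Target 17 is taken back to the 6-hydroxy lactone 16 (one oxidation level lower), and this to the 2-(tert-butylamino)benzofuran 13, in which the C2 carbonyl is masked as nitrogen and O5/O6 are differentiated as OH/OBn.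
2. The route rests on lactone ring B (O1, C2, C3, C3a, C7a): it consists of a phenol oxygen (O1), an aryl-bearing carbon (C3) and a one-carbon unit (C2), all attached at C3a, the only carbon of ring A (C3a, C4–C7, C7a) that carries neither oxygen nor phenyl.
3. Key disconnection: C3–C3a, C2–C3 and O1–C2 are cut together, giving hydroquinone 7, aldehyde 8 and isocyanide 9 (formal [4+1] on an ortho-quinone methide).
4. Hydroquinone 7 comes from 2,5-diphenyl-1,4-benzoquinone 1 by introducing the third oxygen (Thiele–Winter), benzylating it at the hydroxyquinone stage and reducing.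
5. Ring order: ring A is present from the start; ring B is the only ring formed (step 5).

Key step: step 5

## Route

Step 1
Reactants: 1 2,5-diphenyl-1,4-benzoquinone
Product: 2 3,6-diphenylbenzene-1,2,4-triyl triacetate
Conditions: Ac2O, BF3·OEt2 (cat.), 45 °C
Reagents that add atoms: acetic anhydride, CC(=O)OC(C)=O
Why: Thiele–Winter acetoxylation, an acid-catalysed conjugate addition of acetate to the quinone followed by enolisation and acetylation; the two free ring positions are equivalent by symmetry, so one triacetate should form.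

Step 2
Reactants: 2 3,6-diphenylbenzene-1,2,4-triyl triacetate
Product: 4 3-hydroxy-2,5-diphenylcyclohexa-2,5-diene-1,4-dione, via 3,6-diphenylbenzene-1,2,4-triol 3 (not isolated)
Conditions: conc. HCl (cat.), MeOH, reflux, N2; then FeCl3, H2O, rt
Reagents that add atoms: none
Why: Acid-catalysed transesterification frees the triol, and FeCl3 oxidation of its para-dihydroxy pair should give the 2-hydroxy-1,4-quinone, the favoured tautomer over the ortho-quinone.

Step 3
Reactants: 4 3-hydroxy-2,5-diphenylcyclohexa-2,5-diene-1,4-dione; 5 benzyl bromide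
Product: 6 3-(benzyloxy)-2,5-diphenylcyclohexa-2,5-diene-1,4-dione
Conditions: K2CO3, DMF, rt to 50 °C
Reagents that add atoms: none
Why: Williamson O-alkylation of the hydroxyquinone, a vinylogous carboxylic acid; C-alkylation is blocked by the phenyl group on the α-carbon, and alkylation at O3 keeps the more stable para-quinone.

Step 4
Reactants: 6 3-(benzyloxy)-2,5-diphenylcyclohexa-2,5-diene-1,4-dione
Product: 7 2-(benzyloxy)-3,6-diphenylbenzene-1,4-diol
Conditions: Na2S2O4, EtOAc/H2O, rt, Ar
Reagents that add atoms: none
Why: Dithionite reduction of a quinone to its hydroquinone leaves the benzyl ether untouched; the air-sensitive product is used directly.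

Step 5
Reactants: 7 2-(benzyloxy)-3,6-diphenylbenzene-1,4-diol; 8 4-(benzyloxy)benzaldehyde; 9 tert-butyl isocyanide
Product: 13 6-(benzyloxy)-3-[4-(benzyloxy)phenyl]-2-(tert-butylamino)-4,7-diphenylbenzofuran-5-ol, via ortho-hydroxybenzhydrol 10 (not isolated), via ortho-quinone methide 11 (not isolated), via 2-iminodihydrobenzofuran tautomer 12 (not isolated)
Conditions: Sc(OTf)3 (20 mol%), 4 Å MS, degassed toluene, 60 °C, Ar; 9 added slowly
Reagents that add atoms: none
Why: Sc(OTf)3 activates aldehyde 8 for Friedel–Crafts hydroxyalkylation at C3a of 7, which is activated by the ortho hydroxyl and the para benzyloxy group, and benzhydrol 10 then loses water to give ortho-quinone methide 11, stabilised by the 4-benzyloxyphenyl group. The isocyanide carbon adds to the methide carbon C3, and the nitrilium ion is trapped by the O7a phenol in a 5-exo-dig closure of ring B, a formal [4+1] cycloaddition; tautomerisation of iminolactone 12 to the aromatic 2-aminobenzofuran 13 drives the sequence. The closest known reaction type is the acid-catalysed [4+1] annulation of isocyanides with ortho-quinone methides generated from electron-rich phenols and aldehydes or from ortho-hydroxybenzhydrols. No stereocentre remains, because C3 ends sp2. The step needs site selectivity and single incorporation of each component: the first is secured because C3a is the only free ring carbon and O7a the only hydroxyl ortho to it (the C5 hydroxyl is para to O7a and cannot close a ring). The second is secured because the C4 phenyl group shields the methide from a second molecule of 7 while the small isocyanide can still reach it.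

Step 6
Reactants: 13 6-(benzyloxy)-3-[4-(benzyloxy)phenyl]-2-(tert-butylamino)-4,7-diphenylbenzofuran-5-ol
Product: 14 6-(benzyloxy)-3-[4-(benzyloxy)phenyl]-N-tert-butyl-5-methoxy-4,7-diphenylbenzofuran-2-amine
Conditions: Me2SO4, K2CO3, degassed acetone, 40 °C, Ar
Reagents that add atoms: dimethyl sulfate, COS(=O)(=O)OC
Why: Williamson methylation of the single remaining phenol (the other hydroquinone oxygen is now the furan oxygen); carbonate does not deprotonate the hindered NH, and the fully substituted, shielded C3 of the neutral enamine should not compete with the phenoxide.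

Step 7
Reactants: 14 6-(benzyloxy)-3-[4-(benzyloxy)phenyl]-N-tert-butyl-5-methoxy-4,7-diphenylbenzofuran-2-amine
Product: 15 6-(benzyloxy)-3-[4-(benzyloxy)phenyl]-5-methoxy-4,7-diphenylbenzofuran-2(3H)-one (racemic)
Conditions: 2 M HCl (aq), THF, 50 °C
Reagents that add atoms: water, O
Why: Acid hydrolysis of a cyclic ketene N,O-acetal: protonation at C3 gives an O-aryl imidate salt, water adds at C2, and under acidic conditions the tetrahedral intermediate should expel the protonated amine to leave the lactone; benzyl and methyl ethers tolerate dilute acid.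

Step 8
Reactants: 15 6-(benzyloxy)-3-[4-(benzyloxy)phenyl]-5-methoxy-4,7-diphenylbenzofuran-2(3H)-one
Product: 16 6-hydroxy-3-(4-hydroxyphenyl)-5-methoxy-4,7-diphenylbenzofuran-2(3H)-one (racemic)
Conditions: H2 (1 atm), Pd/C (10%), EtOAc, rt
Reagents that add atoms: none
Why: Catalytic hydrogenolysis cleaves both aryl benzyl ethers and leaves the lactone, the methyl ether and the aryl rings intact; a non-nucleophilic solvent avoids opening the aryl lactone.

Step 9
Reactants: 16 6-hydroxy-3-(4-hydroxyphenyl)-5-methoxy-4,7-diphenylbenzofuran-2(3H)-one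
Product: 17 3-(4-hydroxyphenyl)-5-methoxy-4,7-diphenylbenzofuran-2,6-dione (target)
Conditions: DDQ (1.0 equiv), 1,4-dioxane, rt
Reagents that add atoms: none
Why: Dehydrogenation of a para-hydroxybenzylic C–H system: DDQ removes the doubly benzylic C3 hydrogen and the O6 hydrogen, giving the extended para-quinone methide (C6=O, C7=C7a, C3a=C3, C4=C5) and erasing the C3 stereocentre.

## Compound list

1 | 2,5-diphenyl-1,4-benzoquinone | O=C1C=C(c2ccccc2)C(=O)C=C1c1ccccc1 | starting material
2 | 3,6-diphenylbenzene-1,2,4-triyl triacetate | CC(=O)Oc1cc(-c2ccccc2)c(OC(C)=O)c(OC(C)=O)c1-c1ccccc1 | intermediate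
3 | 3,6-diphenylbenzene-1,2,4-triol (formed in situ) | Oc1cc(-c2ccccc2)c(O)c(O)c1-c1ccccc1 | intermediate
4 | 3-hydroxy-2,5-diphenylcyclohexa-2,5-diene-1,4-dione | O=C1C=C(c2ccccc2)C(=O)C(O)=C1c1ccccc1 | intermediate
5 | benzyl bromide | BrCc1ccccc1 | starting material
6 | 3-(benzyloxy)-2,5-diphenylcyclohexa-2,5-diene-1,4-dione | O=C1C=C(c2ccccc2)C(=O)C(OCc2ccccc2)=C1c1ccccc1 | intermediate
7 | 2-(benzyloxy)-3,6-diphenylbenzene-1,4-diol | Oc1cc(-c2ccccc2)c(O)c(OCc2ccccc2)c1-c1ccccc1 | intermediate
8 | 4-(benzyloxy)benzaldehyde | O=Cc1ccc(OCc2ccccc2)cc1 | starting material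
9 | tert-butyl isocyanide | [C-]#[N+]C(C)(C)C | starting material
10 | 2-(benzyloxy)-5-{[4-(benzyloxy)phenyl](hydroxy)methyl}-3,6-diphenylbenzene-1,4-diol (racemic, formed in situ) | Oc1c(C(O)c2ccc(OCc3ccccc3)cc2)c(-c2ccccc2)c(O)c(OCc2ccccc2)c1-c1ccccc1 | intermediate
11 | 3-(benzyloxy)-6-[4-(benzyloxy)benzylidene]-4-hydroxy-2,5-diphenylcyclohexa-2,4-dien-1-one (alkene geometry not defined, formed in situ) | O=C1C(=Cc2ccc(OCc3ccccc3)cc2)C(-c2ccccc2)=C(O)C(OCc2ccccc2)=C1-c1ccccc1 | intermediate
12 | 6-(benzyloxy)-3-[4-(benzyloxy)phenyl]-2-(tert-butylimino)-4,7-diphenyl-2,3-dihydrobenzofuran-5-ol (racemic, formed in situ) | Oc1c(OCc2ccccc2)c(-c2ccccc2)c2OC(=NC(C)(C)C)C(c3ccc(OCc4ccccc4)cc3)c2c1-c1ccccc1 | intermediate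
13 | 6-(benzyloxy)-3-[4-(benzyloxy)phenyl]-2-(tert-butylamino)-4,7-diphenylbenzofuran-5-ol | Oc1c(OCc2ccccc2)c(-c2ccccc2)c2oc(NC(C)(C)C)c(-c3ccc(OCc4ccccc4)cc3)c2c1-c1ccccc1 | intermediate
14 | 6-(benzyloxy)-3-[4-(benzyloxy)phenyl]-N-tert-butyl-5-methoxy-4,7-diphenylbenzofuran-2-amine | COc1c(OCc2ccccc2)c(-c2ccccc2)c2oc(NC(C)(C)C)c(-c3ccc(OCc4ccccc4)cc3)c2c1-c1ccccc1 | intermediate
15 | 6-(benzyloxy)-3-[4-(benzyloxy)phenyl]-5-methoxy-4,7-diphenylbenzofuran-2(3H)-one (racemic) | COc1c(OCc2ccccc2)c(-c2ccccc2)c2OC(=O)C(c3ccc(OCc4ccccc4)cc3)c2c1-c1ccccc1 | intermediate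
16 | 6-hydroxy-3-(4-hydroxyphenyl)-5-methoxy-4,7-diphenylbenzofuran-2(3H)-one (racemic) | COc1c(O)c(-c2ccccc2)c2OC(=O)C(c3ccc(O)cc3)c2c1-c1ccccc1 | intermediate
17 | 3-(4-hydroxyphenyl)-5-methoxy-4,7-diphenylbenzofuran-2,6-dione | COC1=C(c2ccccc2)C2=C(c3ccc(O)cc3)C(=O)OC2=C(c2ccccc2)C1=O | target

## Step count

Total steps: 9. Longest linear sequence: 9 steps (1 to 17); 5, 8 and 9 are purchased.

## Steps most likely to fail

**Step 5 (key step).** Hydroxyalkylation at the hindered C3a by an electron-rich aldehyde may be too slow while the isocyanide ties up the Lewis acid or is consumed by the aldehyde. The ionised benzhydrol may also cyclise onto the neighbouring C4 phenyl ring (fluorene formation) faster than the isocyanide captures it.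
Fallback, from 7 to 16, in which C2 and C3 arrive together in a mandelic acid:
- Pivaloyl chloride and pyridine at 0 °C should acylate the less hindered hydroxyl of 7 (the one ortho to the ring C–H) to give 3-(benzyloxy)-4-hydroxy-2,5-diphenylphenyl pivalate F1.
- Methylation of the remaining hydroxyl (Me2SO4, K2CO3, acetone) gives 3-(benzyloxy)-4-methoxy-2,5-diphenylphenyl pivalate F2.
- NaOMe in MeOH removes the ester to give 3-(benzyloxy)-4-methoxy-2,5-diphenylphenol F3.
- Acid-mediated condensation of F3 with commercial 4-hydroxymandelic acid (TsOH, 1,2-dichloroethane, 70 °C) is the known Friedel–Crafts alkylation and lactonisation of phenols with mandelic acids. At the only free ring position it should give 6-(benzyloxy)-3-(4-hydroxyphenyl)-5-methoxy-4,7-diphenylbenzofuran-2(3H)-one F4.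
- Hydrogenolysis (H2, Pd/C, EtOAc) then gives 16. Loss of the benzyl group during the condensation would be harmless, since it leads to 16 directly.

**Step 1.** Acetoxylation of the poorly soluble, conjugatively deactivated diaryl quinone may stall, with reduction or decomposition taking over.
Fallback, from 1 to 4: Weitz–Scheffer epoxidation with one equivalent of oxidant (H2O2, Na2CO3, THF/H2O, 0 °C) should give 1,4-diphenyl-7-oxabicyclo[4.1.0]hept-3-ene-2,5-dione F5. Cold concentrated H2SO4 then opens the epoxide and enolisation gives hydroxyquinone 4, the known acid rearrangement of quinone epoxides to hydroxyquinones.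

**Step 3.** The ambident hydroxyquinone anion may be alkylated on the C1 carbonyl oxygen, giving an ortho-quinone ether and, after reduction, the wrong hydroxyl pattern; the weakly nucleophilic anion may also react slowly.
Fallback, from 4 to 6: acid-catalysed vinylogous esterification with benzyl alcohol (TsOH, toluene, Dean–Stark). The C3–O bond forms by reversible addition–elimination, so the thermodynamically preferred para-quinone ether 6 should result. No new compound is made.

## Further compounds

F1 | step 5 | 3-(benzyloxy)-4-hydroxy-2,5-diphenylphenyl pivalate | Oc1c(OCc2ccccc2)c(-c2ccccc2)c(OC(=O)C(C)(C)C)cc1-c1ccccc1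
F2 | step 5 | 3-(benzyloxy)-4-methoxy-2,5-diphenylphenyl pivalate | COc1c(OCc2ccccc2)c(-c2ccccc2)c(OC(=O)C(C)(C)C)cc1-c1ccccc1
F3 | step 5 | 3-(benzyloxy)-4-methoxy-2,5-diphenylphenol | COc1c(OCc2ccccc2)c(-c2ccccc2)c(O)cc1-c1ccccc1
F4 | step 5 | 6-(benzyloxy)-3-(4-hydroxyphenyl)-5-methoxy-4,7-diphenylbenzofuran-2(3H)-one (racemic) | COc1c(OCc2ccccc2)c(-c2ccccc2)c2OC(=O)C(c3ccc(O)cc3)c2c1-c1ccccc1
F5 | step 1 | 1,4-diphenyl-7-oxabicyclo[4.1.0]hept-3-ene-2,5-dione (racemic) | O=C1C=C(c2ccccc2)C(=O)C2OC12c1ccccc1
F0 | step 3 | none | none
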